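C1–C15 is the guaianolide half and C1′–C15′ the eudesmanolide half. The norbornene consists of ring C1–C2–C3–C4=C5 bridged by C13′–C11′.
Cuts, in retrosynthetic order: lactone C12–O; C4–CH3 (enol triflate, Negishi); C1–C13′ (radical conjugate addition); C2–C3 (Piancatelli); C3–C11′ (selenolate Michael–aldol). This leads back to α-methylene lactone 16 and furaldehyde 34.
Enabling feature: in ring C1–C5, C2–O is trans to C3–C11′ and C4 can be a ketone. That is a trans-4-hydroxy-5-alkylcyclopent-2-enone, which maps onto a 2-furylcarbinol whose furan (O, C2, C1, C5, C4) is 3,4-fused to the seven-membered ring.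
Forward order of rings: decalin to cis-lactone 16; cycloheptane to fused furan 34; union; furan to cyclopentenone; bicyclo[2.2.1]heptanone; C4=C5 alkene; trans-lactone last.
Stereochemistry: C10′ comes from (S)-Wieland–Miescher ketone and relays C1′, C4′, C7′, C8′. C8 comes from catalytic desymmetrisation of a meso endoperoxide and relays C7, C10. C11′ is set by a convex-face aldol, C2/C3 by conrotation with its sense set by C11′, and C1 by bridging geometry.
Key step: step 22

Remark: read literally, the SMILES (C7′, C8′, C10′, C1′ all S; C7 S, C8 R, C10 R) belongs to the series antipodal to the Inula lactones. Alantolactone-type chiral-pool lactones are therefore not used, and both halves are built de novo.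
Remark: centres that the next operation erases are left undefined in the SMILES. These are the carbinol C3 of 36, the epoxide carbon of 31, C12 of 45, and C4 of F7 and F8.

Step 1
Reactants: 1 (S)-(+)-Wieland–Miescher ketone
Product: 2 (4aS,5S)-5-hydroxy-4a-methyl-4,4a,5,6,7,8-hexahydronaphthalen-2(3H)-one
Conditions: NaBH4 (0.3 equiv), EtOH, 0 °C
Reagents that add atoms: none
Why: Chemoselective borohydride reduction, in which the saturated C1′ ketone reacts before the enone and hydride arrives anti to the angular methyl, so C1′–OH is cis to C10′–CH3.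

Step 2
Reactants: 2 hydroxy enone
Product: 3 bis-TBS compound (C1′–OTBS ether; C7′–OTBS through-conjugated dienol ether, Δ4′ and Δ6′)
Conditions: TBSOTf (2.5 equiv), Et3N, CH2Cl2, 0 °C to rt
Reagents that add atoms: TBSOTf, CC(C)(C)[Si](C)(C)OS(=O)(=O)C(F)(F)F
Why: Silyl triflate/amine soft enolisation gives the thermodynamic extended dienol ether while the same reagent silylates C1′–OH, and no stereocentre is formed.

Step 3
Reactants: 3 bis-TBS compound
Product: 6 C4′-methylene-Δ5′-en-7′-one (C1′–OTBS), via Mannich base 4 (not isolated), via methiodide 5 (not isolated)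
Conditions: Me2N=CH2+ I−, CH2Cl2, 0 °C to rt; MeI; aq NaHCO3, CH2Cl2
Reagents that add atoms: Eschenmoser's salt, C=[N+](C)C.[I-]
Why: Vinylogous Mannich reaction of a 1-silyloxydiene at its γ-terminus C4′, followed by E1cB (Hofmann-type) loss of trimethylamine, installs the exocyclic methylene and erases the transient C4′ centre.

Step 4
Reactants: 6 C4′-methylene dienone
Product: 7 (4′R)-4′-methyl-Δ5′-en-7′-one (C4′–CH3 cis to C10′–CH3, C1′–OTBS)
Conditions: H2 (1 atm), RhCl(PPh3)3 (cat.), benzene–EtOH, rt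
Reagents that add atoms: none
Why: Homogeneous hydrogenation with Wilkinson's catalyst takes the unhindered 1,1-disubstituted alkene and spares the trisubstituted enone, and H2 is delivered anti to C10′–CH3 and C1′–OTBS, which sets C4′.

Step 5
Reactants: 7 4′-methyl enone
Product: 8 cross-conjugated dienyl triflate (C7′–OTf, Δ5′ and Δ7′)
Conditions: LDA, THF, −78 °C; PhNTf2, −78 to 0 °C
Reagents that add atoms: N-phenyltriflimide, O=S(=O)(N(c1ccccc1)S(=O)(=O)C(F)(F)F)C(F)(F)F
Why: Kinetic α′-deprotonation at C8′ and O-triflation give the 2-triflyloxydiene without touching the epimerisable γ-centre C4′.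

Step 6
Reactants: 8 dienyl triflate
Product: 9 ethyl (dien-7′-yl)acetate (C7′–C11′ formed)
Conditions: BrZnCH2CO2Et (Zn, BrCH2CO2Et, THF), Pd(PPh3)4 (cat.), THF–DMPU, 50 °C
Reagents that add atoms: ethyl bromoacetate, CCOC(=O)CBr
Why: Negishi-type cross-coupling of a vinyl triflate with a Reformatsky zinc enolate forms C7′–C11′ under non-basic conditions, so the β,γ-unsaturated ester does not move into conjugation.

Step 7
Reactants: 9 ethyl dienylacetate
Product: 11 Δ5′-en-8′-one bearing the C7′ acetate side chain cis to C10′–CH3, via C8′ borane 10 (not isolated)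
Conditions: BH3·THF, THF, 0 °C; then NMO, TPAP (cat.), 4 Å MS, CH2Cl2, rt
Reagents that add atoms: N-methylmorpholine N-oxide, C[N+]1([O-])CCOCC1
Why: Syn hydroboration places boron on the less substituted diene terminus C8′ and hydrogen on C7′ from the face opposite to C10′–CH3 (sets C7′), and the TPAP/NMO oxidation takes C–B straight to the ketone, so no trans hydroxy ester can lactonise.

Step 8
Reactants: 11 keto ester
Product: 13 cis-fused γ-lactone (C11′H2; H7′ and H8′ cis, lactone on the face of C10′–CH3), via hydroxy ester 12 (not isolated)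
Conditions: NaBH4, MeOH–CH2Cl2, −40 to 0 °C; PPTS (cat.), CH2Cl2, rt
Reagents that add atoms: none
Why: Hydride attacks the C8′ ketone anti to the 1,3-related axial C10′–CH3 and gives the axial alcohol cis to the side chain (sets C8′), which closes the lactone by transesterification.

Step 9
Reactants: 13 cis-lactone
Product: 16 (3aS,5R,8S,8aS,9aS)-8-(TBSO)-5,8a-dimethyl-3-methylidene-octahydronaphtho[2,3-b]furan-2-one (antipode of 1β-hydroxyalantolactone TBS ether), via Mannich base 14 (not isolated), via methiodide 15 (not isolated)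
Conditions: LDA, THF, −78 °C; Me2N=CH2+ I−; MeI, MeOH; aq NaHCO3
Reagents that add atoms: Eschenmoser's salt, C=[N+](C)C.[I-]
Why: Classical α-methylenation of a lactone (enolate Mannich reaction, quaternisation, E1cB elimination), in which the C11′ centre of 14 is erased.

Step 10
Reactants: 17 cyclohepta-1,3-diene
Product: 18 meso-6,7-dioxabicyclo[3.2.2]non-8-ene
Conditions: O2, tetraphenylporphyrin (cat.), hν, CH2Cl2, 0 °C
Reagents that add atoms: dioxygen, O=O
Why: [4+2] cycloaddition of singlet oxygen with the s-cis diene gives the meso endoperoxide.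

Step 11
Reactants: 18 endoperoxide
Product: 19 (R)-4-hydroxycyclohept-2-en-1-one
Conditions: 6′-hydroxy cinchona base, O-acetylated (10 mol %, the pseudoenantiomer that gives R), CH2Cl2, rt
Reagents that add atoms: none
Why: Catalytic enantioselective Kornblum–DeLaMare rearrangement, in which the chiral base removes one of the two enantiotopic bridgehead hydrogens and so sets C8.

Step 12
Reactants: 19 hydroxy enone
Product: 20 (R)-4-(TBSO)cyclohept-2-en-1-one
Conditions: TBSCl, imidazole, DMF, rt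
Reagents that add atoms: TBSCl, CC(C)(C)[Si](C)(C)Cl
Why: Standard silylation of a secondary allylic alcohol, and the stereocentre is untouched.

Step 13
Reactants: 21 2-bromoprop-2-en-1-ol
Product: 22 (2-bromoallyloxy)(tert-butyl)diphenylsilane
Conditions: TBDPSCl, imidazole, CH2Cl2, rt
Reagents that add atoms: TBDPSCl, CC(C)(C)[Si](Cl)(c1ccccc1)c1ccccc1
Why: Standard silylation, with the acid-stable TBDPS group chosen so that the primary allylic ether survives step 22.

Step 14
Reactants: 22 bromoallyl silyl ether; 20 silyloxy enone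
Product: 25 (3S,4R)-4-(TBSO)-3-[3-(TBDPSO)prop-1-en-2-yl]cycloheptanone (C7 side chain trans to C8–O), via vinyllithium 23 (not isolated), via Gilman cuprate 24 (not isolated)
Conditions: 22, t-BuLi (2 equiv), Et2O, −78 °C; CuI (0.5 equiv), −40 °C; 20, −78 °C; aq NH4Cl
Reagents that add atoms: none
Why: Conjugate addition of a vinyl Gilman cuprate to a γ-silyloxy enone takes place anti to the silyloxy group and sets C7 trans to C8–O.

Step 15
Reactants: 25 cycloheptanone
Product: 26 Δ1(10)-enone (6S,5R-disubstituted cyclohept-2-enone)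
Conditions: LDA, THF, −78 °C; PhS(Cl)=N-t-Bu, −78 °C
Reagents that add atoms: none
Why: Kinetic enolisation on the C1 side, remote from the C7 branch, followed by sulfinimidoyl chloride dehydrogenation (Mukaiyama) gives the enone on the side that still needs C10–CH3.

Step 16
Reactants: 26 enone
Product: 27 TMS enol ether C5(OTMS)=C1 with (10R)-CH3 (trans to C8–O, cis to the C7 side chain)
Conditions: Me2CuLi (MeLi, CuI), TMSCl, Et2O–THF, −78 °C; Et3N, cold aq NaHCO3
Reagents that add atoms: lithium dimethylcuprate, [Li+].C[Cu-]C; TMSCl, C[Si](C)(C)Cl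
Why: TMSCl-accelerated cuprate 1,4-addition to the chair-like cycloheptenone with both substituents pseudo-equatorial should occur opposite to the 1,3-related C8–OTBS (sets C10), and the silyl trap fixes the enolate on C1.

Step 17
Reactants: 27 TMS enol ether
Product: 29 C1-hydroxymethylene ketone, via lithium enolate 28 (not isolated)
Conditions: MeLi, THF, 0 °C; HCO2CH2CF3, −78 °C; aq NH4Cl
Reagents that add atoms: 2,2,2-trifluoroethyl formate, O=COCC(F)(F)F
Why: The regiospecific lithium enolate released from the silyl enol ether is C-formylated (Claisen-type) at C1 by a fast formyl donor before it can equilibrate.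

Step 18
Reactants: 29 hydroxymethylene ketone
Product: 30 C1-(butylthiomethylene) ketone
Conditions: n-BuSH, p-TsOH (cat.), benzene, reflux (water removed)
Reagents that add atoms: butane-1-thiol, CCCCS
Why: Acid-catalysed addition–elimination turns the enol into the vinylogous thioester required for the Garst–Spencer furan annulation.

Step 19
Reactants: 30 butylthiomethylene ketone
Product: 32 3,4-fused furan (5,6,7,8-tetrahydro-4H-cyclohepta[c]furan with 7S, 8R, 10R substituents), via spiro-epoxide 31 (not isolated)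
Conditions: Me3S+ I−, n-BuLi, THF, 0 °C; 30; then aq HCl (cat.), THF, rt
Reagents that add atoms: trimethylsulfonium iodide, C[S+](C)C.[I-]
Why: In the Garst–Spencer furan annulation, Corey–Chaykovsky epoxidation of the ketone is followed by acid opening to the sulfur-stabilised allyl cation, closure to the 2,5-dihydrofuran and loss of thiol, which gives the furan O–C2–C1–C5–C4.

Step 20
Reactants: 32 fused furan
Product: 34 furan-2-carbaldehyde (CHO = C3, on the α-carbon C4 next to C5–C6H2), via lithiofuran 33 (not isolated)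
Conditions: n-BuLi, THF, −78 to 0 °C; DMF, −78 °C
Reagents that add atoms: N,N-dimethylformamide, CN(C)C=O
Why: In this furan α-lithiation/formylation the base should take the α-hydrogen beside the CH2-bearing carbon C5 rather than the one flanked by C10(H)CH3.

Step 21
Reactants: 16 α-methylene lactone; 34 furaldehyde
Product: 36 2-furylcarbinol with quaternary C11′ (C3 syn to H7′, C13′H2SePh anti; carbinol epimers), via aluminium enolate 35 (not isolated)
Conditions: Me2AlSePh (AlMe3, PhSeH, toluene, 0 °C), 16, CH2Cl2, −78 to −20 °C; 34, −78 °C; aq Rochelle salt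
Reagents that add atoms: dimethylaluminium benzeneselenolate, C[Al](C)[Se]c1ccccc1
Why: In this tandem Michael–aldol reaction the soft selenolate adds to C13′ and the aluminium enolate attacks the aldehyde on the convex face of the cis-fused lactone (syn to H7′), which sets C11′, while the carbinol configuration is irrelevant.

Step 22
Reactants: 36 2-furylcarbinol
Product: 38 trans-4-hydroxy-5-alkylcyclopent-2-enone fused to the seven-membered ring (C4=O, C1=C5; C3–C11′ on the face of C8–O, C2–OH on the face of C10–CH3), via pentadienyl cation 37 (not isolated)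
Conditions: Dy(OTf)3 (10 mol %), t-BuOH–H2O (5:1), 80 °C
Reagents that add atoms: water, O
Why: Dy(III) ionises the carbinol to the furfuryl oxocarbenium ion, water adds to the free furan α-carbon C2, the hemiacetal opens to the 1,4-dihydroxypentadienyl cation 37 (C3–C4–C5–C1–C2), and a thermal conrotatory 4π electrocyclisation joins C2 to C3 before proton loss gives the enone. This is the Piancatelli rearrangement of 2-furylcarbinols, a Nazarov-type closure, run here on a 3,4-ring-fused furan. The only ring closed is the five-membered ring C1–C5, by 4π-conrotatory electrocyclic closure of a cation that the ring-bound C1=C5 bond locks in the U shape. C2 and C3 arise together: both termini carry their substituent (OH, C11′) outside, so conrotation places C2–OH and C3–C11′ trans, the relation that later makes the acetoxy group syn to the C4=C5 bridge. The sense of rotation is assigned to the adjacent quaternary C11′: allylic strain against C4–OH should put the flat lactone carbonyl C12′ (hydrogen-bond acceptor for C4–OH) beside C4, CH2SePh beside the inside hydrogen and the bulky C7′ anti to the forming bond, so that C2 reaches the C3 face that gives the drawn isomer. The step needs water to attack at C2 only and needs selenide, lactone and silyl ethers to survive; C2 is the sole unsubstituted furan α-position and the catalyst is a water-tolerant, nearly neutral Lewis acid.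

Step 23
Reactants: 38 hydroxy cyclopentenone
Product: 39 C2 acetate
Conditions: Ac2O, pyridine, DMAP (cat.), CH2Cl2, 0 °C
Reagents that add atoms: acetic anhydride, CC(=O)OC(C)=O
Why: Standard acylation of the only free hydroxyl, and E1cB loss of acetate is disfavoured because it would give an antiaromatic cyclopentadienone.

Step 24
Reactants: 39 selenide enone acetate
Product: 40 bicyclo[2.2.1]heptan-2-one (C1–C13′ formed; C12′ endo, C7′ exo, OAc over the C4–C5 bridge; C5–H endo, the C5 epimer converges in step 25)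
Conditions: Bu3SnH (slow addition), AIBN (cat.), benzene (high dilution), 80 °C
Reagents that add atoms: none
Why: In this tin hydride 5-exo-trig radical conjugate addition (intramolecular Giese type) the nucleophilic primary radical C13′ adds to the electrophilic β-carbon C1 on the only face it can reach, that of C3–C11′, which sets the quaternary C1 and closes ring C1–C2–C3–C11′–C13′.

Step 25
Reactants: 40 norbornanone
Product: 41 TMS enol ether C4(OTMS)=C5
Conditions: TMSOTf, Et3N, CH2Cl2, 0 °C to rt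
Reagents that add atoms: TMSOTf, C[Si](C)(C)OS(=O)(=O)C(F)(F)F
Why: Soft enolisation of a ketone can only go towards C5 because C3 is a bridgehead, and acetate and lactone are not enolised under these conditions.

Step 26
Reactants: 41 TMS enol ether
Product: 42 enol triflate C4(OTf)=C5
Conditions: PhNTf2, CsF, DME, rt (triflating agent present before fluoride)
Reagents that add atoms: N-phenyltriflimide, O=S(=O)(N(c1ccccc1)S(=O)(=O)C(F)(F)F)C(F)(F)F
Why: Fluoride-triggered release of the enolate in the presence of the triflating agent gives the enol triflate without an external strong base, and the internal quench should outrun acetyl transfer from C2–O.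

Step 27
Reactants: 42 enol triflate
Product: 43 tris-silylated C4-methyl norbornene
Conditions: Me2Zn, Pd(PPh3)4 (cat.), THF, 50 °C
Reagents that add atoms: dimethylzinc, C[Zn]C
Why: Negishi methylation of a vinyl triflate installs C15 and fixes the C4=C5 alkene, and esters tolerate the organozinc reagent.

Step 28
Reactants: 43 tris-silyl ether
Product: 44 triol (C8–OH, C12–OH, C1′–OH; C2–OAc kept)
Conditions: TBAF, AcOH (1:1), THF, rt to 45 °C
Reagents that add atoms: none
Why: Buffered fluoride desilylation removes all three silyl groups at once without cleaving or moving the acetate.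

Step 29
Reactants: 44 triol
Product: 46 target, via lactol 45 (not isolated)
Conditions: MnO2 (activated, excess), CH2Cl2, rt
Reagents that add atoms: none
Why: Chemoselective MnO2 oxidation takes the allylic C12–OH to the enal, C8–OH closes the lactol and a second oxidation gives the trans-fused α-methylene-γ-lactone, while the unactivated C1′–OH is untouched.

Compound list
1 | (S)-(+)-Wieland–Miescher ketone | O=C1CC[C@@]2(C)C(=C1)CCCC2=O | starting material
2 | (4aS,5S)-5-hydroxy-4a-methyl-4,4a,5,6,7,8-hexahydronaphthalen-2(3H)-one | O=C1CC[C@@]2(C)C(=C1)CCC[C@@H]2O | intermediate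
3 | C1′-OTBS, C7′-OTBS extended dienol ether | CC(C)(C)[Si](C)(C)OC=1CC[C@@]2(C)C(C=1)=CCC[C@@H]2O[Si](C)(C)C(C)(C)C | intermediate
4 | C4′-(dimethylaminomethyl) enone (not isolated) | O=C1CC[C@@]2(C)C(=C1)[C@@H](CN(C)C)CC[C@@H]2O[Si](C)(C)C(C)(C)C | intermediate
5 | methiodide of 4 (not isolated) | O=C1CC[C@@]2(C)C(=C1)[C@@H](C[N+](C)(C)C)CC[C@@H]2O[Si](C)(C)C(C)(C)C.[I-] | intermediate
6 | C4′-methylene-Δ5′-en-7′-one | O=C1CC[C@@]2(C)C(=C1)C(=C)CC[C@@H]2O[Si](C)(C)C(C)(C)C | intermediate
7 | (4′R)-4′-methyl-Δ5′-en-7′-one | O=C1CC[C@@]2(C)C(=C1)[C@H](C)CC[C@@H]2O[Si](C)(C)C(C)(C)C | intermediate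
8 | C7′ dienyl triflate | O=S(=O)(OC1=CC[C@@]2(C)C(=C1)[C@H](C)CC[C@@H]2O[Si](C)(C)C(C)(C)C)C(F)(F)F | intermediate
9 | ethyl (dien-7′-yl)acetate | CCOC(=O)CC1=CC[C@@]2(C)C(=C1)[C@H](C)CC[C@@H]2O[Si](C)(C)C(C)(C)C | intermediate
10 | C8′ borane (not isolated) | B[C@@H]1C[C@@]2(C)C(=C[C@H]1CC(=O)OCC)[C@H](C)CC[C@@H]2O[Si](C)(C)C(C)(C)C | intermediate
11 | Δ5′-en-8′-one ester | O=C1C[C@@]2(C)C(=C[C@H]1CC(=O)OCC)[C@H](C)CC[C@@H]2O[Si](C)(C)C(C)(C)C | intermediate
12 | cis-8′-hydroxy ester (not isolated) | O[C@H]1C[C@@]2(C)C(=C[C@H]1CC(=O)OCC)[C@H](C)CC[C@@H]2O[Si](C)(C)C(C)(C)C | intermediate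
13 | cis-fused γ-lactone (C11′H2) | C1C(=O)O[C@H]2C[C@@]3(C)C(=C[C@H]21)[C@H](C)CC[C@@H]3O[Si](C)(C)C(C)(C)C | intermediate
14 | C11′-(dimethylaminomethyl) lactone (not isolated) | CN(C)C[C@@H]1C(=O)O[C@H]2C[C@@]3(C)C(=C[C@H]21)[C@H](C)CC[C@@H]3O[Si](C)(C)C(C)(C)C | intermediate
15 | methiodide of 14 (not isolated) | C[N+](C)(C)C[C@@H]1C(=O)O[C@H]2C[C@@]3(C)C(=C[C@H]21)[C@H](C)CC[C@@H]3O[Si](C)(C)C(C)(C)C.[I-] | intermediate
16 | antipodal 1β-(TBSO)alantolactone | C=C1C(=O)O[C@H]2C[C@@]3(C)C(=C[C@H]21)[C@H](C)CC[C@@H]3O[Si](C)(C)C(C)(C)C | intermediate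
17 | cyclohepta-1,3-diene | C1=CC=CCCC1 | starting material
18 | meso-6,7-dioxabicyclo[3.2.2]non-8-ene | C1C[C@@H]2C=C[C@H](C1)OO2 | intermediate
19 | (R)-4-hydroxycyclohept-2-en-1-one | O=C1C=C[C@H](O)CCC1 | intermediate
20 | (R)-4-(TBSO)cyclohept-2-en-1-one | O=C1C=C[C@H](O[Si](C)(C)C(C)(C)C)CCC1 | intermediate
21 | 2-bromoprop-2-en-1-ol | C=C(Br)CO | starting material
22 | (2-bromoallyloxy)(tert-butyl)diphenylsilane | C=C(Br)CO[Si](c1ccccc1)(c1ccccc1)C(C)(C)C | intermediate
23 | vinyllithium from 22 (not isolated) | [Li]C(=C)CO[Si](c1ccccc1)(c1ccccc1)C(C)(C)C | intermediate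
24 | lithium divinylcuprate from 23 (not isolated) | [Li+].C=C(CO[Si](c1ccccc1)(c1ccccc1)C(C)(C)C)[Cu-]C(=C)CO[Si](c1ccccc1)(c1ccccc1)C(C)(C)C | intermediate
25 | (3S,4R)-3,4-disubstituted cycloheptanone | O=C1C[C@@H](C(=C)CO[Si](c2ccccc2)(c2ccccc2)C(C)(C)C)[C@H](O[Si](C)(C)C(C)(C)C)CCC1 | intermediate
26 | Δ1(10)-enone | O=C1C[C@@H](C(=C)CO[Si](c2ccccc2)(c2ccccc2)C(C)(C)C)[C@H](O[Si](C)(C)C(C)(C)C)CC=C1 | intermediate
27 | TMS enol ether with (10R)-CH3 | C[Si](C)(C)OC1=C[C@H](C)C[C@@H](O[Si](C)(C)C(C)(C)C)[C@H](C(=C)CO[Si](c2ccccc2)(c2ccccc2)C(C)(C)C)C1 | intermediate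
28 | lithium enolate (not isolated) | [Li]OC1=C[C@H](C)C[C@@H](O[Si](C)(C)C(C)(C)C)[C@H](C(=C)CO[Si](c2ccccc2)(c2ccccc2)C(C)(C)C)C1 | intermediate
29 | C1-hydroxymethylene ketone | O=C1C(=CO)[C@H](C)C[C@@H](O[Si](C)(C)C(C)(C)C)[C@H](C(=C)CO[Si](c2ccccc2)(c2ccccc2)C(C)(C)C)C1 | intermediate
30 | C1-(butylthiomethylene) ketone | O=C1C(=CSCCCC)[C@H](C)C[C@@H](O[Si](C)(C)C(C)(C)C)[C@H](C(=C)CO[Si](c2ccccc2)(c2ccccc2)C(C)(C)C)C1 | intermediate
31 | spiro-epoxide (not isolated) | C1OC12C(=CSCCCC)[C@H](C)C[C@@H](O[Si](C)(C)C(C)(C)C)[C@H](C(=C)CO[Si](c3ccccc3)(c3ccccc3)C(C)(C)C)C2 | intermediate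
32 | 3,4-fused furan | c1occ2[C@H](C)C[C@@H](O[Si](C)(C)C(C)(C)C)[C@H](C(=C)CO[Si](c3ccccc3)(c3ccccc3)C(C)(C)C)Cc12 | intermediate
33 | 2-lithiofuran (not isolated) | [Li]c1occ2[C@H](C)C[C@@H](O[Si](C)(C)C(C)(C)C)[C@H](C(=C)CO[Si](c3ccccc3)(c3ccccc3)C(C)(C)C)Cc12 | intermediate
34 | fused furan-2-carbaldehyde | O=Cc1occ2[C@H](C)C[C@@H](O[Si](C)(C)C(C)(C)C)[C@H](C(=C)CO[Si](c3ccccc3)(c3ccccc3)C(C)(C)C)Cc12 | intermediate
35 | aluminium enolate of the selenolate adduct (not isolated) | c1ccccc1[Se]CC1=C(O[Al](C)C)O[C@H]2C[C@@]3(C)C(=C[C@H]21)[C@H](C)CC[C@@H]3O[Si](C)(C)C(C)(C)C | intermediate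
36 | 2-furylcarbinol with quaternary C11′ | c1ccccc1[Se]C[C@]2(C(=O)O[C@H]3C[C@@]4(C)C(=C[C@H]32)[C@H](C)CC[C@@H]4O[Si](C)(C)C(C)(C)C)C(O)c1occ5[C@H](C)C[C@@H](O[Si](C)(C)C(C)(C)C)[C@H](C(=C)CO[Si](c6ccccc6)(c6ccccc6)C(C)(C)C)Cc15 | intermediate
37 | 1,4-dihydroxypentadienyl cation (not isolated) | OC(=C[C@]1(C[Se]c2ccccc2)C(=O)O[C@H]3C[C@@]4(C)C(=C[C@H]31)[C@H](C)CC[C@@H]4O[Si](C)(C)C(C)(C)C)C5=C(C=[OH+])[C@H](C)C[C@@H](O[Si](C)(C)C(C)(C)C)[C@H](C(=C)CO[Si](c6ccccc6)(c6ccccc6)C(C)(C)C)C5 | intermediate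
38 | trans-4-hydroxy-5-alkylcyclopentenone | c1ccccc1[Se]C[C@]2(C(=O)O[C@H]3C[C@@]4(C)C(=C[C@H]32)[C@H](C)CC[C@@H]4O[Si](C)(C)C(C)(C)C)[C@@H]5C(=O)C6=C([C@H]5O)[C@H](C)C[C@@H](O[Si](C)(C)C(C)(C)C)[C@H](C(=C)CO[Si](c7ccccc7)(c7ccccc7)C(C)(C)C)C6 | intermediate
39 | C2 acetate of 38 | c1ccccc1[Se]C[C@]2(C(=O)O[C@H]3C[C@@]4(C)C(=C[C@H]32)[C@H](C)CC[C@@H]4O[Si](C)(C)C(C)(C)C)[C@@H]5C(=O)C6=C([C@H]5OC(C)=O)[C@H](C)C[C@@H](O[Si](C)(C)C(C)(C)C)[C@H](C(=C)CO[Si](c7ccccc7)(c7ccccc7)C(C)(C)C)C6 | intermediate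
40 | spiro-lactone bicyclo[2.2.1]heptan-2-one | CC(C)(C)[Si](C)(C)O[C@@H]1C[C@@H](C)[C@]23C[C@]4(C(=O)O[C@H]5C[C@@]6(C)C(=C[C@H]54)[C@H](C)CC[C@@H]6O[Si](C)(C)C(C)(C)C)[C@H](C(=O)[C@H]2C[C@H]1C(=C)CO[Si](c7ccccc7)(c7ccccc7)C(C)(C)C)[C@@H]3OC(C)=O | intermediate
41 | TMS enol ether C4(OTMS)=C5 | CC(C)(C)[Si](C)(C)O[C@@H]1C[C@@H](C)[C@]23C[C@]4(C(=O)O[C@H]5C[C@@]6(C)C(=C[C@H]54)[C@H](C)CC[C@@H]6O[Si](C)(C)C(C)(C)C)[C@H](C(O[Si](C)(C)C)=C2C[C@H]1C(=C)CO[Si](c7ccccc7)(c7ccccc7)C(C)(C)C)[C@@H]3OC(C)=O | intermediate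
42 | enol triflate C4(OTf)=C5 | CC(C)(C)[Si](C)(C)O[C@@H]1C[C@@H](C)[C@]23C[C@]4(C(=O)O[C@H]5C[C@@]6(C)C(=C[C@H]54)[C@H](C)CC[C@@H]6O[Si](C)(C)C(C)(C)C)[C@H](C(OS(=O)(=O)C(F)(F)F)=C2C[C@H]1C(=C)CO[Si](c7ccccc7)(c7ccccc7)C(C)(C)C)[C@@H]3OC(C)=O | intermediate
43 | tris-silylated C4-methyl norbornene | CC(C)(C)[Si](C)(C)O[C@@H]1C[C@@H](C)[C@]23C[C@]4(C(=O)O[C@H]5C[C@@]6(C)C(=C[C@H]54)[C@H](C)CC[C@@H]6O[Si](C)(C)C(C)(C)C)[C@H](C(C)=C2C[C@H]1C(=C)CO[Si](c7ccccc7)(c7ccccc7)C(C)(C)C)[C@@H]3OC(C)=O | intermediate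
44 | triol acetate | O[C@@H]1C[C@@H](C)[C@]23C[C@]4(C(=O)O[C@H]5C[C@@]6(C)C(=C[C@H]54)[C@H](C)CC[C@@H]6O)[C@H](C(C)=C2C[C@H]1C(=C)CO)[C@@H]3OC(C)=O | intermediate
45 | C12 lactol (not isolated) | C=C1C(O)O[C@@H]2C[C@@H](C)[C@]34C[C@]5(C(=O)O[C@H]6C[C@@]7(C)C(=C[C@H]65)[C@H](C)CC[C@@H]7O)[C@H](C(C)=C3C[C@@H]12)[C@@H]4OC(C)=O | intermediate
46 | target | C=C1C(=O)O[C@@H]2C[C@@H](C)[C@]34C[C@]5(C(=O)O[C@H]6C[C@@]7(C)C(=C[C@H]65)[C@H](C)CC[C@@H]7O)[C@H](C(C)=C3C[C@@H]12)[C@@H]4OC(C)=O | target

Total step count: 29. Longest linear sequence: 19 steps (17 to 46 through steps 10–12, 14–20 and 21–29).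

Steps most likely to fail

Step 22. Both conrotatory senses may compete, which would mean poor control by C11′. The hindered carbinol may also cleave by retro-aldol, and silyl ethers may be lost in the hot aqueous Lewis acid. The fallback sets out from 36 and forms the same C2–C3 bond by an equilibrating aldol instead of an electrocyclisation. Ionic hydrogenation (Et3SiH, BF3·OEt2, CH2Cl2, −78 °C) gives the 2-alkylfuran F1. Photooxygenation (O2, sensitiser, hν, −78 °C) followed by PPh3, which reduces the endoperoxide and any selenoxide, opens the furan to the (Z)-4-oxo-enal F2. Mild amine base then closes the C3 enolate onto the C2 aldehyde under thermodynamic control to the trans aldol, which is 38.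

Step 21. The selenolate may be lost again by retro-Michael reaction, and the tetrasubstituted enolate may attack the ortho-substituted furaldehyde too slowly. The fallback sets out from 16 (and 32) and reverses the polarity at C3. The same aluminium enolate 35 is trapped with monomeric formaldehyde, a small electrophile that still enters on the convex face, to give the hydroxymethyl lactone F3. Parikh–Doering oxidation gives the non-enolisable aldehyde F4. Addition of the lithiofuran 33 (from 32, n-BuLi) at −78 °C to this aldehyde returns to 36.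

Step 24. Hydrogen transfer to the primary radical may outrun closure onto the fully substituted C1, which has to build a strained ring and a quaternary centre at once. The fallback sets out from 34 and 16 and replaces the stepwise C3–C11′/C1–C13′ construction by a [4+2] cycloaddition, while the Piancatelli event still makes C2–C3. NaBH4 gives the furfuryl alcohol F5. Dy(OTf)3 in aqueous t-BuOH gives the 4-hydroxycyclopentenone F6. MeMgCl/CeCl3 gives the diol F7. Ac2O/pyridine acetylates the secondary hydroxyl only, to give the monoacetate F8. Burgess dehydration gives the 5-acetoxycyclopentadiene F9, which is trapped at once with 16. The cycloaddition should run endo, with C13′H2 bonding to the substituted terminus C1 and approach anti to C10–CH3 and C2–OAc. This returns to 43.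

Further compounds
F1 | step 22 | 2-alkylfuran (C3H2) | c1ccccc1[Se]C[C@]2(C(=O)O[C@H]3C[C@@]4(C)C(=C[C@H]32)[C@H](C)CC[C@@H]4O[Si](C)(C)C(C)(C)C)Cc1occ5[C@H](C)C[C@@H](O[Si](C)(C)C(C)(C)C)[C@H](C(=C)CO[Si](c6ccccc6)(c6ccccc6)C(C)(C)C)Cc15
F2 | step 22 | (Z)-4-oxo-enal (C4 ketone, C2 aldehyde on C1=C5) | c1ccccc1[Se]C[C@]2(C(=O)O[C@H]3C[C@@]4(C)C(=C[C@H]32)[C@H](C)CC[C@@H]4O[Si](C)(C)C(C)(C)C)CC(=O)C5=C(C=O)[C@H](C)C[C@@H](O[Si](C)(C)C(C)(C)C)[C@H](C(=C)CO[Si](c6ccccc6)(c6ccccc6)C(C)(C)C)C5
F3 | step 21 | C11′-(hydroxymethyl)-C11′-(phenylselanylmethyl) lactone | c1ccccc1[Se]C[C@]2(C(=O)O[C@H]3C[C@@]4(C)C(=C[C@H]32)[C@H](C)CC[C@@H]4O[Si](C)(C)C(C)(C)C)CO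
F4 | step 21 | C11′-formyl-C11′-(phenylselanylmethyl) lactone | c1ccccc1[Se]C[C@]2(C(=O)O[C@H]3C[C@@]4(C)C(=C[C@H]32)[C@H](C)CC[C@@H]4O[Si](C)(C)C(C)(C)C)C=O
F5 | step 24 | fused furfuryl alcohol | OCc1occ2[C@H](C)C[C@@H](O[Si](C)(C)C(C)(C)C)[C@H](C(=C)CO[Si](c3ccccc3)(c3ccccc3)C(C)(C)C)Cc12
F6 | step 24 | fused 4-hydroxycyclopent-2-enone (C3H2) | C1C(=O)C2=C([C@H]1O)[C@H](C)C[C@@H](O[Si](C)(C)C(C)(C)C)[C@H](C(=C)CO[Si](c3ccccc3)(c3ccccc3)C(C)(C)C)C2
F7 | step 24 | C2,C4-diol (C4 tertiary, methylated) | C1C(C)(O)C2=C([C@H]1O)[C@H](C)C[C@@H](O[Si](C)(C)C(C)(C)C)[C@H](C(=C)CO[Si](c3ccccc3)(c3ccccc3)C(C)(C)C)C2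
F8 | step 24 | C2 monoacetate of F7 | C1C(C)(O)C2=C([C@H]1OC(C)=O)[C@H](C)C[C@@H](O[Si](C)(C)C(C)(C)C)[C@H](C(=C)CO[Si](c3ccccc3)(c3ccccc3)C(C)(C)C)C2
F9 | step 24 | 5-acetoxycyclopentadiene (C1=C5–C4=C3) | C1=C(C)C2=C([C@H]1OC(C)=O)[C@H](C)C[C@@H](O[Si](C)(C)C(C)(C)C)[C@H](C(=C)CO[Si](c3ccccc3)(c3ccccc3)C(C)(C)C)C2
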